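The gas brings a small charge: a saturated solution holds 200 mM, far less than the 4.00 M of starting material and other conformer together in the flask. I supposed that each product takes one unit of gas, so the flask has to renew that load 20.0 times.

| setting | Friday's | Tuesday's | flask |
|---|---|---|---|
| starting material | 2 M | 2 M | 2.0 M |
| other conformer | 1.3 M | 3 M | 2.00 M |
| gas | 200 mM (held) | 200 mM (held) | 200 mM (held) |
| remark | run made earlier | run made earlier |  |
| time |  |  | 15 d |

| run | time / d | target / % | isomer of the product / % |
|---|---|---|---|
| Friday's | 2.50 | 33 | 27 |
| Friday's | 5.00 | 55 | 46 |
| Friday's | 6.00 | 51 | 45 |
| Friday's | 10.0 | 56 | 45 |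
| Tuesday's | 2.50 | 22 | 19 |
| Tuesday's | 5.00 | 45 | 36 |
| Tuesday's | 6.00 | 53 | 44 |
| Tuesday's | 10.0 | 54 | 44 |

(standard deviation of a reading: 1.5 percentage points)

- share of target in target plus isomer of the product at 2.5 h
- share of target in target plus isomer of the product at 30 h
- share of target in target plus isomer of the product at 15 d

- the numbers in the tables scatter with a standard deviation of 1.5 percentage points
- at the start none of the gas is in solution

So I counted turnovers. I read the rate of product formation from each run's first reading. Friday's run gave 0.792 M d⁻¹ and Tuesday's run, with a different charge, gave 0.820 M d⁻¹. These agree within the scatter, so gas uptake looked like the rate-limiting step, and I used the mean, 0.806 M d⁻¹, for the flask. Dividing the saturation concentration by this rate gave 5.96 h: the turnover time T, the time in which a flask uses one saturated load of gas.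

I then took the share of target in two ways. The first carried the readings forward: Friday's last reading gives 55.4%. The second counted turnovers. The first readings stood at 10.1 turnovers, so a departure confined to the first turnover reached them divided by that count. A departure of 15 percentage points could therefore hide in the scatter.

The flask should finish after about 4.96 d, earlier than 15 d. Spread over its whole count of turnovers, that departure shrinks to 0.76 points, less than the scatter, so at 15 d I kept 55.4%. At 30 h it stands at 5.03 turnovers, and I allowed 3 points around that share. At 2.5 h it stands at 0.419 turnovers. There the ways part, and the first one cheats, because it carries an average over many turnovers to a time shorter than T. I kept 55.4% with the full margin.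

The forecast gave 55%, 55% and 55%, saying of the share: “It doesn't change with conversion”.

The flask gave 48.6%, 54.1% and 54.8%.

    starting material ⇌ other conformer (K = 0.610, k = 0.222 h⁻¹)
    starting material + coupling partner → target (k = 0.956 M⁻¹ h⁻¹)
    coupling partner + other conformer → isomer of the product (k = 1.30 M⁻¹ h⁻¹)
    gas ⇌ coupling partner, rate k4*(csat - [coupling partner]) (kL = 0.185 h⁻¹)

The coupling partner is the dissolved gas. At 0.419 turnovers the flask stood 6.8 points below the share I had kept, inside my margin. The neighbouring flask, charged with 0.50 M of other conformer, needs 12.5 turnovers by the same count. On the same clock it gave 64.0% at 2.5 h, which is 8.6 points above the share I had kept and also inside the margin. At 30 h it gave 55.8%, and at 15 d it held 55.5% of target.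

(The earlier runs and the new flask are calculated on assumed constants, and the scatter is random.)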